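## The problem

24-Nor-spiculoic acid B is a trans-fused 3a,6,7,7a-tetrahydro-3H-indene: a cyclopentene (C1=C2, ethyl on C1) joined across C3a–C7a to a cyclohexene (C4=C5, methyl on C4). Five stereocentres must be set: C3, C3a, C7a and the two adjacent quaternary carbons C6 (ethyl, E-styryl) and C7 (methyl, CO2H). No stereocentre lies outside the bicycle, so the chain of control is short. C7, C7a and C3a can be fixed together by a cycloaddition; C6 can then be set from C4 by a 1,3-transfer across the C4=C5 allyl unit; C3 can be set from C3a. The acid sits on a neopentyl carbon, so its ester cannot be cleaved by attack at the carbonyl carbon. Strong acid would lactonise the acid onto C4=C5, and a free C6–CH2OH cis to the C7 carboxyl derivative would close a γ-lactone. The feature that opens the structure is the 1,4-relation across the cyclohexene of C7 (methyl, carboxyl) and C4 (methyl, sp2). If the carboxyl oxygen is placed on C4, a C7–C(=O)–O–C4 bridge appears, and that bridged lactone is the adduct of a 3,6-dimethyl-2-pyrone with an alkene spanning C7a and C3a.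

## Retrosynthesis

**Styryl group and acid.** The Cα=Cβ bond of the styryl group of 23 is cut back to aldehyde 21 (Horner–Wadsworth–Emmons, via ester 22). A one-carbon arm is preferred to a vinyl or styryl group carried from the start, because an alkenyl pyrone would offer a second, less hindered diene. The acid is masked as a 2-(trimethylsilyl)ethyl ester, cleaved at silicon. Aldehyde 21 is taken directly from the triethylsilyl ether 20, so that no free alcohol ever stands beside the C7 ester.

**Cyclopentene.** The C2–C3 bond of 20 is cut. An alkylidene carbene on C2, made from ethyl ketone 17, inserts into the methylene C–H of the C3a ethyl group. Against a metathesis closure this needs no stereocentre and no alkene in the dienophile, and ketone 17 is monocyclic with one stereocentre fewer. The forward step must choose the secondary C–H over others and the correct diastereotopic hydrogen.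

**Functional-group changes.** Ketone 17 comes from thioester 16, this from imide 15, and 15 from acid 14 by esterification. These steps form no skeletal bond; they remove the auxiliary and protect the acid before the carbene step.

**Quaternary C6.** The C6–ethyl bond of 14 is cut together with re-forming the C4–O bond, giving bridged allylic lactone 13. Forward, an ethyl cuprate opens the lactone by anti SN2′ attack, which sets C6, the C4=C5 alkene and the free acid in one step. It asks for attack at a fully substituted alkene carbon next to a quaternary bridgehead.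

**Key disconnection.** Lactone 13 comes from bromo lactone 12 by hydrodebromination. Adduct 12 is cut at C7–C7a and C3a–C4 into pyrone 7 and enoyl imide 11. This [4+2] turns two flat, simple partners into a bicycle with four stereocentres. The E alkene gives the trans ring fusion, the endo mode puts the acyl group on the correct face, and the chelate model calls for the (R)-benzyl auxiliary. A pyrone carrying only the C3 methyl would not secure the orientation, since the ring oxygen directs the other way. Pyrone 7 therefore carries a bromine on C5, which is removed after the cycloaddition.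

**Building blocks.** Pyrone 7 is traced through 6, 5, 4 and 3 to 4-hydroxy-6-methyl-2H-pyran-2-one 1 (bromination, silylation, Stille hydroxymethylation, triflation, C-methylation). Imide 11 comes from acid 8 and oxazolidinone 9.

## Roads not taken

Alternative 1: Both ring alkenes (C1=C2 and C4=C5) are cut. Forward, the second-generation Grubbs catalyst would close the cyclopentene and then the cyclohexene of the open-chain pentaene ester A2, giving the vinyl ester A1; the second closure uses one of two diastereotopic vinyl groups on C6. Merits: both rings form in one catalytic step, C3 would come from a defined building block, and there is no regiochemical question. Weak points: A2 needs C3, C3a, C7a and quaternary C7 set in an open chain next to the divinyl carbon. The cyclohexene closure joins a 1,1-disubstituted alkene to a neopentyl vinyl group. Nothing obvious biases the choice between the two vinyl groups, and the remaining vinyl group must still be arylated. This road is better at C3 and in orientation. The chosen plan sets against it that C7, C7a, C3a and then C6 are fixed in a rigid ring by stereospecific steps from flat precursors.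

Alternative 2: The C6–C7 bond is cut. Forward, the silyl ketene acetal of the δ-lactone A4 would undergo Ireland–Claisen rearrangement to the cyclohexene acid A3, with the lactone contracting into the carbocycle; two metathesis arms then close the cyclopentene. Merits: the bond between the two quaternary carbons forms by an intramolecular sigmatropic shift, the styryl group is present from the start, and the acid is set free in the same step. For that bond this road is better than an intermolecular cuprate attack. Weak points: A4 must be assembled with the C4 carbinol configuration and the C5=C6 geometry both correct. A tetrasubstituted ketene acetal must be formed from an α-branched lactone, the shift must pass a boat-like transition state, and a ring-closing step still follows. The chosen plan sets against it a much shorter access to the core and fewer stereo-elements to prepare beforehand.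

Alternative 3: The C5–C6 bond is cut. Forward, oxidative addition of the (Z)-alkenyl iodide A6 and 6-exo carbopalladation of its ethyl-substituted alkene would close the cyclohexene, and β-hydride elimination toward the benzylic CH2 would give the E-styrene of ester A5. Merits: the quaternary centre, the ring and the styrene arise in one late step, and no handle needs later conversion; the end game is shorter than in the chosen plan. Weak points: the facial selectivity at C6 rests only on the neighbouring C7 (methyl against ester). The insertion must form a quaternary carbon beside a quaternary carbon, and A6 needs a long preparation. The chosen plan sets against it the stereospecific anti delivery at C6 and the early settling of the ring fusion.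

Key step: step 7

Assumption: atoms are numbered as in indene (C1 ethyl-bearing alkene carbon, C7 carboxyl-bearing carbon); β is the ring face carrying the C7 carboxyl carbon, α the opposite face; pyrone C3, C4, C5 and C6 become C7, C6, C5 and C4.

## Steps

Step 1
Reactants: 1 4-hydroxy-6-methyl-2H-pyran-2-one
Product: 3 4-hydroxy-3,6-dimethyl-2H-pyran-2-one, via 6-methyl-3-methylidenepyran-2,4-dione 2 (not isolated)
Conditions: aq. CH2O, diethyl 2,6-dimethyl-1,4-dihydropyridine-3,5-dicarboxylate, L-proline (cat.), CH2Cl2, rt
Reagents that add atoms: formaldehyde, C=O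
Why: Knoevenagel condensation of the cyclic 1,3-dicarbonyl with formaldehyde gives 2, which is reduced at once by hydride transfer from the dihydropyridine (organocatalytic reductive alkylation); excess reductant keeps 2 from adding a second pyrone.

Step 2
Reactants: 3 4-hydroxy-3,6-dimethyl-2H-pyran-2-one
Product: 4 3,6-dimethyl-2-oxo-2H-pyran-4-yl trifluoromethanesulfonate
Conditions: Tf2O, Et3N, CH2Cl2, −78 → 0 °C
Reagents that add atoms: trifluoromethanesulfonic anhydride, O=S(=O)(OS(=O)(=O)C(F)(F)F)C(F)(F)F
Why: O-sulfonylation of the vinylogous acid; the C3 methyl blocks reaction at carbon.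

Step 3
Reactants: 4 3,6-dimethyl-2-oxo-2H-pyran-4-yl trifluoromethanesulfonate
Product: 5 4-(hydroxymethyl)-3,6-dimethyl-2H-pyran-2-one
Conditions: Bu3SnCH2OH, Pd(PPh3)4 (cat.), LiCl, 1,4-dioxane, 90 °C
Reagents that add atoms: (tributylstannyl)methanol, CCCC[Sn](CCCC)(CCCC)CO
Why: Stille coupling of a vinylogous acyl triflate with an α-hydroxymethyl stannane; the activated C4–O bond adds readily to palladium and LiCl assists transmetalation.

Step 4
Reactants: 5 4-(hydroxymethyl)-3,6-dimethyl-2H-pyran-2-one
Product: 6 3,6-dimethyl-4-[(triethylsilyloxy)methyl]-2H-pyran-2-one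
Conditions: Et3SiCl, imidazole, CH2Cl2, 0 °C
Reagents that add atoms: chlorotriethylsilane, CC[Si](Cl)(CC)CC
Why: Standard silylation of a primary alcohol; triethylsilyl is chosen because a primary triethylsilyl ether can later be oxidised directly under Swern conditions.

Step 5
Reactants: 6 3,6-dimethyl-4-[(triethylsilyloxy)methyl]-2H-pyran-2-one
Product: 7 5-bromo-3,6-dimethyl-4-[(triethylsilyloxy)methyl]-2H-pyran-2-one
Conditions: NBS, DMF, rt, dark
Reagents that add atoms: N-bromosuccinimide, O=C1CCC(=O)N1Br
Why: Electrophilic bromination at the only free ring carbon, C5, the enol-ether-like position β to the ring oxygen; polar conditions in the dark suppress radical attack on the methyl groups.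

Step 6
Reactants: 8 (E)-pent-2-enoic acid; 9 (R)-4-benzyloxazolidin-2-one
Product: 11 (R)-4-benzyl-3-[(E)-pent-2-enoyl]oxazolidin-2-one, via pivalic (E)-pent-2-enoic anhydride 10 (not isolated)
Conditions: PivCl, Et3N, THF, −20 °C; then 9, LiCl, rt
Reagents that add atoms: none
Why: Mixed-anhydride N-acylation of the oxazolidinone; no strong base is used, so the E alkene is not isomerised.

Step 7
Reactants: 7 5-bromo-3,6-dimethyl-4-[(triethylsilyloxy)methyl]-2H-pyran-2-one; 11 (R)-4-benzyl-3-[(E)-pent-2-enoyl]oxazolidin-2-one
Product: 12 (R)-4-benzyl-3-{[7-bromo-6-ethyl-1,4-dimethyl-3-oxo-8-[(triethylsilyloxy)methyl]-2-oxabicyclo[2.2.2]oct-7-en-5-yl]carbonyl}oxazolidin-2-one (acyl group endo; ethyl syn to the lactone bridge)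
Conditions: Et2AlCl (2.0 equiv), CH2Cl2, −78 → −20 °C
Reagents that add atoms: none
Why: Concerted, asynchronous [4+2] cycloaddition: the pyrone diene adds suprafacially across the alkene of 11, which is held s-cis and activated as the cationic bidentate chelate with Et2AlCl, so C7–C7a and C3a–C4 form together, and the ring ester survives as the O–C(=O) bridge because the reaction runs far below the temperature of CO2 loss. The closest known reactions are the thermal cycloadditions of 5-bromo-2-pyrones with acrylate-type dienophiles, which give isolable bridged lactones, and the Et2AlCl-promoted cycloadditions of N-enoyl oxazolidinones with simple dienes. The one ring closed is the carbocyclic six-membered ring C3a–C4–C5–C6–C7–C7a, by intermolecular [4+2] with the lactone left as a two-atom bridge. The bridgeheads C7 and C4 are fixed relative to each other, and C7a and C3a come out trans because the E geometry of 11 is carried through. The imide carbonyl on C7a ends syn to the new C5=C6 bridge through the endo (Alder) transition state. The absolute sense comes from the benzyl group of the (R)-auxiliary, which blocks one face of the chelate so that the diene adds to the Cα-re face. The step needs the acyl-bearing carbon to bond to the carbonyl-side terminus (C7): the C5 bromine (a para-type director in 5-bromopyrones) and the C7 methyl both favour this, and the bromine also blocks electrophilic attack at C5 and slows CO2 loss from the adduct.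

Step 8
Reactants: 12 bromo lactone
Product: 13 (R)-4-benzyl-3-{[6-ethyl-1,4-dimethyl-3-oxo-8-[(triethylsilyloxy)methyl]-2-oxabicyclo[2.2.2]oct-7-en-5-yl]carbonyl}oxazolidin-2-one (configuration as 12)
Conditions: Bu3SnH, Et3B (cat.), air, toluene, rt
Reagents that add atoms: none
Why: Radical hydrodebromination of an alkenyl bromide by a tin hydride chain, started at room temperature so the bridged lactone is not heated; no stereocentre is touched.

Step 9
Reactants: 13 bridged lactone
Product: 14 6-{[(R)-4-benzyl-2-oxooxazolidin-3-yl]carbonyl}-2,5-diethyl-1,4-dimethyl-2-[(triethylsilyloxy)methyl]cyclohex-3-ene-1-carboxylic acid (β: carboxyl, silyloxymethyl, 5-ethyl; α: 1-methyl, 2-ethyl, 6-acyl)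
Conditions: EtMgBr, CuBr·SMe2 (as Et2CuMgBr), THF–Me2S, −40 → 0 °C; aq. NaH2PO4
Reagents that add atoms: ethylmagnesium bromide, CC[Mg]Br
Why: Copper-mediated anti SN2′ substitution of an allylic lactone: copper attacks C6 on the α face, opposite the C4–O bond, C4=C5 forms and the carboxylate leaves, so ethyl is α and the silyloxymethyl arm β at C6. A stoichiometric cuprate with no free Grignard reagent spares the imide.

Step 10
Reactants: 14 acid
Product: 15 2-(trimethylsilyl)ethyl ester of 14
Conditions: Me3SiCH2CH2OH, PPh3, DIAD, THF, 0 °C → rt
Reagents that add atoms: 2-(trimethylsilyl)ethanol, C[Si](C)(C)CCO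
Why: Mitsunobu esterification: the carboxylate attacks the activated primary alcohol, so the hindered acyl carbon is never the electrophile; it is done at once so the free acid does not stand beside the acid-labile silyl ether.

Step 11
Reactants: 15 imide ester
Product: 16 2-(trimethylsilyl)ethyl 2,5-diethyl-6-[(ethylsulfanyl)carbonyl]-1,4-dimethyl-2-[(triethylsilyloxy)methyl]cyclohex-3-ene-1-carboxylate (configuration as 14)
Conditions: EtSH, n-BuLi, THF, 0 °C
Reagents that add atoms: ethanethiol, CCS
Why: Thiolate cleavage of the N-acyl oxazolidinone at the exocyclic carbonyl (transthioesterification), reliable for hindered imides; auxiliary 9 is recovered.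

Step 12
Reactants: 16 thioester
Product: 17 2-(trimethylsilyl)ethyl 2,5-diethyl-1,4-dimethyl-6-propanoyl-2-[(triethylsilyloxy)methyl]cyclohex-3-ene-1-carboxylate (configuration as 14)
Conditions: Et2CuLi (EtLi, CuI), Et2O, −78 → −40 °C
Reagents that add atoms: ethyllithium, [Li]CC
Why: Acylation of a lithium dialkylcuprate by a thioester gives the ketone and stops there; the neopentyl ester is untouched and C7a keeps its more stable equatorial acyl group.

Step 13
Reactants: 17 ethyl ketone
Product: 20 2-(trimethylsilyl)ethyl 1,6-diethyl-3,4,7-trimethyl-6-[(triethylsilyloxy)methyl]-3a,6,7,7a-tetrahydro-3H-indene-7-carboxylate (ring stereocentres as in 23; C3 methyl α), via diazoalkene 18 (not isolated), via alkylidene carbene 19 (not isolated)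
Conditions: Me3SiCHN2, n-BuLi, THF, −78 °C → rt
Reagents that add atoms: (trimethylsilyl)diazomethane, C[Si](C)(C)C=[N+]=[N-]
Why: Lithiated trimethylsilyldiazomethane adds to the ketone, Peterson-type loss of Me3SiOLi gives 18, and loss of N2 gives carbene 19. 1,5 C–H insertion into the methylene of the C3a ethyl group (secondary C–H preferred over the primary C–H of the C7 methyl) closes the cyclopentene with C1=C2 in place. The hydrogen taken is the one that leaves the new C3 methyl on the α face, away from C4 and its methyl.

Step 14
Reactants: 20 silyl ether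
Product: 21 2-(trimethylsilyl)ethyl 1,6-diethyl-6-formyl-3,4,7-trimethyl-3a,6,7,7a-tetrahydro-3H-indene-7-carboxylate (configuration as 20)
Conditions: (COCl)2, DMSO, CH2Cl2, −78 → −40 °C; Et3N, → 0 °C
Reagents that add atoms: none
Why: Direct Swern oxidation of a primary triethylsilyl ether: the chlorosulfonium salt takes the ether oxygen, chloride removes silicon, and the alkoxysulfonium ylide collapses to the aldehyde. No free alcohol or alkoxide appears, so the cis C7 ester cannot be attacked to form a γ-lactone.

Step 15
Reactants: 21 aldehyde
Product: 22 2-(trimethylsilyl)ethyl ester of 24-nor-spiculoic acid B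
Conditions: (EtO)2P(O)CH2Ph, NaH, THF, 0 → 50 °C
Reagents that add atoms: diethyl benzylphosphonate, CCOP(=O)(Cc1ccccc1)OCC
Why: Horner–Wadsworth–Emmons olefination with an aryl-stabilised phosphonate carbanion, which is E-selective; the aldehyde has no α-hydrogen, so warming does no harm.

Step 16
Reactants: 22 ester
Product: 23 24-nor-spiculoic acid B, (3R,3aS,6S,7R,7aR)-1,6-diethyl-3,4,7-trimethyl-6-[(E)-2-phenylethenyl]-3a,6,7,7a-tetrahydro-3H-indene-7-carboxylic acid
Conditions: TBAF, THF, rt; cold dilute aq. KHSO4
Reagents that add atoms: none
Why: Fluoride attacks silicon of the 2-(trimethylsilyl)ethyl ester, which fragments to ethene, Me3SiF and the carboxylate; the hindered carbonyl carbon is not involved and the brief cold acidification is too mild to lactonise the acid onto C4=C5.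

## Compound list

1 | 4-hydroxy-6-methyl-2H-pyran-2-one | Cc1cc(O)cc(=O)o1 | starting material
2 | 6-methyl-3-methylidene-2H-pyran-2,4(3H)-dione | C=C1C(=O)C=C(C)OC1=O | intermediate (not isolated)
3 | 4-hydroxy-3,6-dimethyl-2H-pyran-2-one | Cc1cc(O)c(C)c(=O)o1 | intermediate
4 | 3,6-dimethyl-2-oxo-2H-pyran-4-yl trifluoromethanesulfonate | Cc1cc(OS(=O)(=O)C(F)(F)F)c(C)c(=O)o1 | intermediate
5 | 4-(hydroxymethyl)-3,6-dimethyl-2H-pyran-2-one | Cc1cc(CO)c(C)c(=O)o1 | intermediate
6 | 3,6-dimethyl-4-[(triethylsilyloxy)methyl]-2H-pyran-2-one | Cc1cc(CO[Si](CC)(CC)CC)c(C)c(=O)o1 | intermediate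
7 | 5-bromo-3,6-dimethyl-4-[(triethylsilyloxy)methyl]-2H-pyran-2-one | Cc1oc(=O)c(C)c(CO[Si](CC)(CC)CC)c1Br | intermediate
8 | (E)-pent-2-enoic acid | CC/C=C/C(=O)O | starting material
9 | (R)-4-benzyloxazolidin-2-one | O=C1OC[C@@H](Cc2ccccc2)N1 | starting material
10 | pivalic (E)-pent-2-enoic anhydride | CC/C=C/C(=O)OC(=O)C(C)(C)C | intermediate (not isolated)
11 | (R)-4-benzyl-3-[(E)-pent-2-enoyl]oxazolidin-2-one | CC/C=C/C(=O)N1[C@H](Cc2ccccc2)COC1=O | intermediate
12 | bromo lactone adduct; lactone bridge C7–C(=O)–O–C4 on the β face, imide carbonyl on C7a endo (α), ethyl on C3a β, bromine on C5 | C[C@]12C(=O)O[C@](C)(C(Br)=C1CO[Si](CC)(CC)CC)[C@@H](CC)[C@@H]2C(=O)N3[C@H](Cc4ccccc4)COC3=O | intermediate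
13 | bridged lactone, as 12 with hydrogen on C5 | C[C@]12C(=O)O[C@](C)(C=C1CO[Si](CC)(CC)CC)[C@@H](CC)[C@@H]2C(=O)N3[C@H](Cc4ccccc4)COC3=O | intermediate
14 | cyclohexene acid; C7 CO2H β and CH3 α, C6 CH2OSiEt3 β and ethyl α, C7a imide carbonyl α, C3a ethyl β | CC[C@@H]1C(C)=C[C@@](CO[Si](CC)(CC)CC)(CC)[C@](C)(C(=O)O)[C@H]1C(=O)N2[C@H](Cc3ccccc3)COC2=O | intermediate
15 | 2-(trimethylsilyl)ethyl ester of 14 | CC[C@@H]1C(C)=C[C@@](CO[Si](CC)(CC)CC)(CC)[C@](C)(C(=O)OCC[Si](C)(C)C)[C@H]1C(=O)N2[C@H](Cc3ccccc3)COC2=O | intermediate
16 | S-ethyl thioester at C7a, configuration as 14 | CC[C@@H]1C(C)=C[C@@](CO[Si](CC)(CC)CC)(CC)[C@](C)(C(=O)OCC[Si](C)(C)C)[C@H]1C(=O)SCC | intermediate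
17 | ethyl ketone (propanoyl on C7a), configuration as 14 | CC[C@@H]1C(C)=C[C@@](CO[Si](CC)(CC)CC)(CC)[C@](C)(C(=O)OCC[Si](C)(C)C)[C@H]1C(=O)CC | intermediate
18 | diazoalkene from 17 (C=C=N2 in place of C=O) | CC[C@@H]1C(C)=C[C@@](CO[Si](CC)(CC)CC)(CC)[C@](C)(C(=O)OCC[Si](C)(C)C)[C@H]1C(CC)=C=[N+]=[N-] | intermediate (not isolated)
19 | alkylidene carbene from 18 | CC[C@@H]1C(C)=C[C@@](CO[Si](CC)(CC)CC)(CC)[C@](C)(C(=O)OCC[Si](C)(C)C)[C@H]1C(CC)=[C] | intermediate (not isolated)
20 | trans-fused tetrahydroindene, C6 CH2OSiEt3 β, C3 methyl α, 2-(trimethylsilyl)ethyl ester | CCC1=C[C@@H](C)[C@@H]2C(C)=C[C@@](CO[Si](CC)(CC)CC)(CC)[C@](C)(C(=O)OCC[Si](C)(C)C)[C@@H]12 | intermediate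
21 | C6 aldehyde, configuration as 20 | CCC1=C[C@@H](C)[C@@H]2C(C)=C[C@@](C=O)(CC)[C@](C)(C(=O)OCC[Si](C)(C)C)[C@@H]12 | intermediate
22 | 2-(trimethylsilyl)ethyl ester of 24-nor-spiculoic acid B | CCC1=C[C@@H](C)[C@@H]2C(C)=C[C@@](/C=C/c3ccccc3)(CC)[C@](C)(C(=O)OCC[Si](C)(C)C)[C@@H]12 | intermediate
23 | 24-nor-spiculoic acid B | CCC1=C[C@@H](C)[C@@H]2C(C)=C[C@@](/C=C/c3ccccc3)(CC)[C@](C)(C(=O)O)[C@@H]12 | target

## Step count and risks

Total: 16 steps. Longest linear sequence: 15 steps (steps 1–5 and 7–16).

**Step 7 (key step).** The most likely failure is reversal of the orientation, with the acyl-bearing carbon bonding to the oxygen-bearing terminus. The cationic aluminium chelate makes the transition state polar, and the ring oxygen then stabilises charge at C4. Conjugate addition without ring closure, or binding of the Lewis acid by the pyrone carbonyl, could also stop the reaction. Fallback: run the cycloaddition of 7 and 11 without Lewis acid at 12–15 kbar in CH2Cl2, the uncatalysed mode in which 5-bromopyrones are known to give this orientation. Facial control is then given up, and the auxiliary is used as a resolving handle: the two endo diastereomers are separated and the route continues from 12. No new compound is made.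

**Step 9.** Delivery of ethyl to the wrong allylic terminus (C4, direct substitution) or no reaction at all is possible. C6 is fully substituted, it lies next to quaternary C7, and its α face is flanked by the endo imide. Fallback: from 13, cleave the auxiliary first with EtSH/n-BuLi to give the thioester lactone F1. The endo group is then small and no imide is present, so excess EtMgBr with CuBr·SMe2 can be used under more forcing conditions. This converts the thioester into the ethyl ketone and opens the lactone in one operation, giving the keto acid F2. Mitsunobu esterification with Me3SiCH2CH2OH returns to 17.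

**Step 13.** Poor discrimination between the two diastereotopic C–H bonds would give C3 epimers. Enolisation of the hindered ketone instead of addition, or insertion into the C7 methyl, are the other risks. Fallback: from 15, LiOH/H2O2 gives the C7a carboxylic acid F3; i-BuOCOCl/Et3N then CH2N2 gives the diazoketone F4; Rh2(OAc)4 effects 1,5 C–H insertion to the cyclopentanone F5, where the carboxylate ligands on rhodium can be varied to tune the selectivity at C3. KN(SiMe3)2/PhNTf2 enolises toward the CH2 and gives the enol triflate F6; Fe(acac)3-catalysed coupling with EtMgBr returns to 20.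

**Step 14.** Silyl transfer at the neopentyl oxygen may be slow. If the silyl group is lost before the alkoxysulfonium salt forms, the alcohol can close onto the C7 ester. Fallback: from 20, remove the silyl group under weakly acidic conditions (PPTS, MeOH, 0 °C) to the alcohol F7 and oxidise it at once with Dess–Martin periodinane/NaHCO3 to 21. The neutral alcohol attacks the hindered ester only slowly if it is not stored.

**Step 15.** Addition to an aldehyde held between two quaternary carbons may be slow, and forcing may erode the E selectivity. Fallback: from 21, Takai iodo-olefination (CrCl2, CHI3) gives the (E)-alkenyl iodide F8, and Suzuki coupling with PhB(OH)2 (Pd(PPh3)4, K2CO3) returns to 22.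

## Further compounds

F0 | step 7 | none | none
F1 | step 9 | S-ethyl thioester of the bridged lactone (13 with C(=O)SEt on C7a) | C[C@]12C(=O)O[C@](C)(C=C1CO[Si](CC)(CC)CC)[C@@H](CC)[C@@H]2C(=O)SCC
F2 | step 9 | keto acid (17 with free CO2H on C7) | CC[C@@H]1C(C)=C[C@@](CO[Si](CC)(CC)CC)(CC)[C@](C)(C(=O)O)[C@H]1C(=O)CC
F3 | step 13 | C7a carboxylic acid (15 with CO2H in place of the imide) | CC[C@@H]1C(C)=C[C@@](CO[Si](CC)(CC)CC)(CC)[C@](C)(C(=O)OCC[Si](C)(C)C)[C@H]1C(=O)O
F4 | step 13 | diazoketone on C7a | CC[C@@H]1C(C)=C[C@@](CO[Si](CC)(CC)CC)(CC)[C@](C)(C(=O)OCC[Si](C)(C)C)[C@H]1C(=O)C=[N+]=[N-]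
F5 | step 13 | trans-fused hexahydroinden-1-one (C1 ketone, C3 methyl α) | O=C1C[C@@H](C)[C@@H]2C(C)=C[C@@](CO[Si](CC)(CC)CC)(CC)[C@](C)(C(=O)OCC[Si](C)(C)C)[C@@H]12
F6 | step 13 | C1 enol triflate of F5 (C1=C2) | O=S(=O)(OC1=C[C@@H](C)[C@@H]2C(C)=C[C@@](CO[Si](CC)(CC)CC)(CC)[C@](C)(C(=O)OCC[Si](C)(C)C)[C@@H]12)C(F)(F)F
F7 | step 14 | C6 hydroxymethyl compound (20 without the triethylsilyl group) | CCC1=C[C@@H](C)[C@@H]2C(C)=C[C@@](CO)(CC)[C@](C)(C(=O)OCC[Si](C)(C)C)[C@@H]12
F8 | step 15 | (E)-2-iodoethenyl compound on C6 | CCC1=C[C@@H](C)[C@@H]2C(C)=C[C@@](/C=C/I)(CC)[C@](C)(C(=O)OCC[Si](C)(C)C)[C@@H]12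
A1 | alternative 1 | trans-fused bicyclic methyl ester with a vinyl group on C6 | CCC1=C[C@@H](C)[C@@H]2C(C)=C[C@@](C=C)(CC)[C@](C)(C(=O)OC)[C@@H]12
A2 | alternative 1 | open-chain pentaene methyl ester with a divinyl quaternary C6 | C=CC(CC)(C=C)[C@](C)(C(=O)OC)[C@@H](C(CC)=C)[C@@H](C(C)=C)[C@H](C)C=C
A3 | alternative 2 | cyclohex-3-ene carboxylic acid with both quaternary carbons, the E-styryl group and two metathesis arms | C=C(CC)[C@H]1[C@H]([C@H](C)C=C)C(C)=C[C@@](/C=C/c2ccccc2)(CC)[C@]1(C)C(=O)O
A4 | alternative 2 | δ-lactone with methyl and dienyl arm on the carbinol carbon C4 (C4 configuration and C5=C6 geometry drawn for a boat-like transition state; C7 unspecified) | O=C1O[C@](C)(/C=C(CC)/C=C/c2ccccc2)[C@@H]([C@H](C)C=C)[C@H](C(CC)=C)C1C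
A5 | alternative 3 | methyl ester of 24-nor-spiculoic acid B | CCC1=C[C@@H](C)[C@@H]2C(C)=C[C@@](/C=C/c3ccccc3)(CC)[C@](C)(C(=O)OC)[C@@H]12
A6 | alternative 3 | cyclopentene with a (Z)-alkenyl iodide arm on C3a and an ethyl-substituted alkene on C7 (drawn as E) | CCC1=C[C@@H](C)[C@H](/C(C)=C\I)[C@H]1[C@@](C)(C(=O)OC)/C(CC)=C/Cc1ccccc1
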